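**Plan**

1. Retrosynthesis cuts the aryl ester bond between the galloyl C=O and O3' first, then, in one operation, the C2–C3 and O1–C2 bonds of the pyran ring.
2. This second cut contracts the pyran to a five-membered lactol, 4,6-bis(benzyloxy)-2,3-dihydrobenzofuran-2-ol, which holds O1, C3, C4, C4a and C8a, and leaves C2 as a B-ring benzylic sulfonium ylide.
3. The enabling feature is that C3 sits at the aldehyde oxidation level when O1 and the C4–C3 arm of the A ring form a lactol, while the 4'-oxygen para to C2 makes C2 the electrophilic end of an aryl epoxide. A benzylic ylide carbon (nucleophile first, electrophile second) can therefore be inserted into the O1–C3 bond.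
4. Forward order: B-ring sulfonium salt from methyl gallate (O4'/O5' as diphenylmethylene ketal, O3' as allyl ether); A-ring lactol from 3,5-bis(benzyloxy)phenol; ring expansion of the lactol ring to the chroman; deallylation, galloylation of the freed 3'-phenol, one hydrogenolysis.
5. Both stereocentres come from the chiral sulfide in the key step: a (2S,3S)-trans-epoxide is formed and C2 is inverted once in the 6-endo closure to give (2R,3S). The racemic lactol centre is erased through the achiral open-chain aldehyde.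

Key step: step 10

Assumption: the benzylide of (1S,4S,5S)-isothiocineole, made from (S)-limonene, is taken to give (S,S)-trans-epoxides; if the sense of induction is the reverse, (R)-limonene is used in step 5 and nothing else changes.

**Step 1**
Reactants: 1 methyl gallate
Product: 2 methyl 7-hydroxy-2,2-diphenyl-1,3-benzodioxole-5-carboxylate
Conditions: Ph2CCl2, neat, 180 °C, 15 min
Reagents that add atoms: dichlorodiphenylmethane, ClC(Cl)(c1ccccc1)c1ccccc1
Why: Ketal formation between the gem-dichloride and two adjacent phenols (a dioxole can only span vicinal oxygens) should leave exactly one phenol free, which differentiates O3' from O4'/O5' (known catechol protection).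

**Step 2**
Reactants: 2 methyl 7-hydroxy-2,2-diphenyl-1,3-benzodioxole-5-carboxylate
Product: 3 methyl 7-(allyloxy)-2,2-diphenyl-1,3-benzodioxole-5-carboxylate
Conditions: allyl bromide, K2CO3, DMF, rt
Reagents that add atoms: allyl bromide, C=CCBr
Why: Williamson etherification of the single free phenol installs a temporary group that is orthogonal to benzyl ethers and to the ketal.

**Step 3**
Reactants: 3 methyl 7-(allyloxy)-2,2-diphenyl-1,3-benzodioxole-5-carboxylate
Product: 4 [7-(allyloxy)-2,2-diphenyl-1,3-benzodioxol-5-yl]methanol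
Conditions: LiAlH4, THF, 0 °C
Reagents that add atoms: none
Why: Hydride reduction of the benzoate ester to the benzylic alcohol; allyl ether and ketal are inert to LiAlH4.

**Step 4**
Reactants: 4 [7-(allyloxy)-2,2-diphenyl-1,3-benzodioxol-5-yl]methanol
Product: 5 7-(allyloxy)-5-(bromomethyl)-2,2-diphenyl-1,3-benzodioxole
Conditions: CBr4, PPh3, CH2Cl2, 0 °C
Reagents that add atoms: tetrabromomethane, BrC(Br)(Br)Br
Why: Appel bromination under neutral conditions should convert the electron-rich benzylic alcohol into the bromide without acid that could touch the ketal.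

**Step 5**
Reactants: 6 (S)-(−)-limonene
Product: 7 (1S,4S,5S)-4,7,7-trimethyl-6-thiabicyclo[3.2.1]octane (isothiocineole)
Conditions: S8, γ-terpinene, neat, 110 °C; distillation
Reagents that add atoms: sulfur, S1SSSSSSS1
Why: Radical addition of sulfur across both C=C bonds of limonene with γ-terpinene as hydrogen donor closes the thiabicycle in one step (known preparation of this sulfide); the limonene stereocentre dictates both bridgeheads and hydrogen delivery from the open face sets the methyl-bearing centre.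

**Step 6**
Reactants: 5 7-(allyloxy)-5-(bromomethyl)-2,2-diphenyl-1,3-benzodioxole; 7 (1S,4S,5S)-isothiocineole
Product: 8 (1S,4S,5S)-6-{[7-(allyloxy)-2,2-diphenyl-1,3-benzodioxol-5-yl]methyl}-4,7,7-trimethyl-6-thiabicyclo[3.2.1]octan-6-ium tetrafluoroborate
Conditions: NaBF4 (aq.), CH2Cl2, rt
Reagents that add atoms: sodium tetrafluoroborate, [Na+].F[B-](F)(F)F
Why: SN2 alkylation of the thioether by the benzylic bromide, driven by exchange of bromide for non-nucleophilic tetrafluoroborate, should give one sulfonium diastereomer by attack through the less hindered sulfur lone pair.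

**Step 7**
Reactants: 9 3,5-bis(benzyloxy)phenol
Product: 10 1-(allyloxy)-3,5-bis(benzyloxy)benzene
Conditions: allyl bromide, K2CO3, acetone, reflux
Reagents that add atoms: allyl bromide, C=CCBr
Why: Williamson etherification of the phenol sets up the sigmatropic shift of the next step.

**Step 8**
Reactants: 10 1-(allyloxy)-3,5-bis(benzyloxy)benzene
Product: 12 2-allyl-3,5-bis(benzyloxy)phenol, via ortho-dienone 11 (not isolated)
Conditions: N,N-diethylaniline, 200 °C
Reagents that add atoms: none
Why: Aromatic Claisen rearrangement ([3,3]-shift, then tautomerisation of the dienone) delivers the allyl group to the ortho carbon; the two ortho positions are equivalent, so one isomer is expected.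

**Step 9**
Reactants: 12 2-allyl-3,5-bis(benzyloxy)phenol
Product: 15 4,6-bis(benzyloxy)-2,3-dihydro-1-benzofuran-2-ol (racemic lactol), via 1,2-diol 13 (not isolated), via hydroxy aldehyde 14 (not isolated)
Conditions: OsO4 (2 mol %), NaIO4, 2,6-lutidine, dioxane/H2O, rt
Reagents that add atoms: osmium tetroxide (catalytic oxygen carrier), O=[Os](=O)(=O)=O; sodium periodate, [Na+].[O-]I(=O)(=O)=O; water, O
Why: Lemieux–Johnson cleavage (catalytic dihydroxylation, periodate glycol cleavage) should turn the allyl group into the arylacetaldehyde, which is trapped by the neighbouring phenol as the five-membered lactol, racemic at a carbon whose configuration is erased later.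

**Step 10**
Reactants: 15 4,6-bis(benzyloxy)-2,3-dihydro-1-benzofuran-2-ol; 8 isothiocineole-derived benzylsulfonium tetrafluoroborate
Product: 19 (2R,3S)-2-[7-(allyloxy)-2,2-diphenyl-1,3-benzodioxol-5-yl]-5,7-bis(benzyloxy)chroman-3-ol, via potassium phenolate aldehyde 16 (not isolated), via sulfonium ylide 17 (not isolated), via trans-epoxide 18 (not isolated)
Conditions: KHMDS (2.1 equiv), THF, −78 → −30 °C; then (±)-CSA (1.3 equiv), CH2Cl2, −30 → 0 °C, one pot
Reagents that add atoms: none
Why: Proposed new method: KHMDS deprotonates lactol 15, whose alkoxide opens to the potassium phenolate 16 of the arylacetaldehyde, and converts salt 8 into benzylide 17, whose carbanion adds to the aldehyde carbon (future C3) to give the anti-betaine, which closes 3-exo-tet with loss of the sulfide to the trans-epoxide, protonated on acidification to epoxy phenol 18; the phenol oxygen then opens the protonated epoxide at its benzylic carbon (future C2) in a 6-endo-tet, SN2-like closure with inversion, so the ArCH carbon has been inserted between the ring oxygen and the hemiacetal carbon and the five-membered lactol ring becomes the six-membered pyran. The closest known reaction types are the asymmetric sulfonium-benzylide (Corey–Chaykovsky-type) epoxidation of aldehydes, its use on cyclic hemiaminals where the liberated N–H opens the aryl epoxide in the endo mode to 2-aryl-3-hydroxypiperidines, and the acid-catalysed 6-endo cyclisation of 2-(3-aryloxiranylmethyl)phenols to flavan-3-ols. C3 is set in the C–C bond formation, where the rigid bicyclic sulfide fixes the ylide conformation and shields one face and the preference for the anti-betaine should give the (2S,3S)-trans-epoxide; C2 is set by the same reagent control at the ylide carbon and is then inverted once, stereospecifically, in the ring closure, which turns the trans-epoxide into the 2,3-trans (2R,3S) flavanol, while the racemic hemiacetal centre of 15 is erased on the way. The step needs 6-endo over 5-exo opening and carbonyl addition over enolisation of the arylacetaldehyde: the first should be secured by the 4'-oxygen para to the benzylic carbon, which makes that carbon the electrophilic terminus once the epoxide is protonated, and by keeping the basic phase cold and short so that the phenoxide does not attack in the 5-exo mode; the second by the low temperature and the non-nucleophilic base.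

**Step 11**
Reactants: 19 (2R,3S)-2-[7-(allyloxy)-2,2-diphenyl-1,3-benzodioxol-5-yl]-5,7-bis(benzyloxy)chroman-3-ol
Product: 20 (2R,3S)-5,7-bis(benzyloxy)-2-(7-hydroxy-2,2-diphenyl-1,3-benzodioxol-5-yl)chroman-3-ol
Conditions: Pd(PPh3)4 (5 mol %), morpholine, THF, rt
Reagents that add atoms: none
Why: Pd(0) ionises the aryl allyl ether to a π-allyl complex that is trapped by morpholine (Tsuji–Trost deallylation), which should leave benzyl ethers, ketal and the free 3-OH untouched.

**Step 12**
Reactants: 20 (2R,3S)-5,7-bis(benzyloxy)-2-(7-hydroxy-2,2-diphenyl-1,3-benzodioxol-5-yl)chroman-3-ol; 21 3,4,5-tris(benzyloxy)benzoyl chloride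
Product: 22 6-[(2R,3S)-5,7-bis(benzyloxy)-3-hydroxychroman-2-yl]-2,2-diphenyl-1,3-benzodioxol-4-yl 3,4,5-tris(benzyloxy)benzoate
Conditions: K2CO3, acetone, 0 °C → rt
Reagents that add atoms: none
Why: Under carbonate only the phenol is ionised, so the aroyl chloride should acylate the 3'-phenoxide and not the neutral secondary 3-OH (chemoselective phenol esterification without an acyl-transfer catalyst).

**Step 13**
Reactants: 22 6-[(2R,3S)-5,7-bis(benzyloxy)-3-hydroxychroman-2-yl]-2,2-diphenyl-1,3-benzodioxol-4-yl 3,4,5-tris(benzyloxy)benzoate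
Product: 23 gallocatechin 3'-O-gallate, (2R,3S)
Conditions: H2 (1 atm), 20 % Pd(OH)2/C, THF/MeOH, rt
Reagents that add atoms: none
Why: Hydrogenolysis of the five benzyl aryl ethers and of the doubly benzylic diphenylmethylene ketal over Pearlman's catalyst under neutral conditions should leave the aryl ester and both stereocentres untouched.

**Compound list**

1 | methyl gallate | COC(=O)c1cc(O)c(O)c(O)c1 | starting material
2 | methyl 7-hydroxy-2,2-diphenyl-1,3-benzodioxole-5-carboxylate | COC(=O)c1cc(O)c2OC(c3ccccc3)(c3ccccc3)Oc2c1 | intermediate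
3 | methyl 7-(allyloxy)-2,2-diphenyl-1,3-benzodioxole-5-carboxylate | COC(=O)c1cc(OCC=C)c2OC(c3ccccc3)(c3ccccc3)Oc2c1 | intermediate
4 | [7-(allyloxy)-2,2-diphenyl-1,3-benzodioxol-5-yl]methanol | OCc1cc(OCC=C)c2OC(c3ccccc3)(c3ccccc3)Oc2c1 | intermediate
5 | 7-(allyloxy)-5-(bromomethyl)-2,2-diphenyl-1,3-benzodioxole | BrCc1cc(OCC=C)c2OC(c3ccccc3)(c3ccccc3)Oc2c1 | intermediate
6 | (S)-(−)-limonene | CC1=CC[C@H](CC1)C(C)=C | starting material
7 | (1S,4S,5S)-4,7,7-trimethyl-6-thiabicyclo[3.2.1]octane (isothiocineole) | C[C@H]1CC[C@H]2C[C@@H]1SC2(C)C | intermediate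
8 | (1S,4S,5S)-6-{[7-(allyloxy)-2,2-diphenyl-1,3-benzodioxol-5-yl]methyl}-4,7,7-trimethyl-6-thiabicyclo[3.2.1]octan-6-ium tetrafluoroborate | C[C@H]1CC[C@H]2C[C@@H]1[S+](Cc1cc(OCC=C)c3OC(c4ccccc4)(c4ccccc4)Oc3c1)C2(C)C.F[B-](F)(F)F | intermediate
9 | 3,5-bis(benzyloxy)phenol | Oc1cc(OCc2ccccc2)cc(OCc2ccccc2)c1 | starting material
10 | 1-(allyloxy)-3,5-bis(benzyloxy)benzene | C=CCOc1cc(OCc2ccccc2)cc(OCc2ccccc2)c1 | intermediate
11 | 6-allyl-3,5-bis(benzyloxy)cyclohexa-2,4-dien-1-one (not isolated) | O=C1C=C(OCc2ccccc2)C=C(OCc2ccccc2)C1CC=C | intermediate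
12 | 2-allyl-3,5-bis(benzyloxy)phenol | C=CCc1c(O)cc(OCc2ccccc2)cc1OCc1ccccc1 | intermediate
13 | 3-[2,4-bis(benzyloxy)-6-hydroxyphenyl]propane-1,2-diol, racemic (not isolated) | OCC(O)Cc1c(O)cc(OCc2ccccc2)cc1OCc1ccccc1 | intermediate
14 | 2-[2,4-bis(benzyloxy)-6-hydroxyphenyl]acetaldehyde (not isolated) | O=CCc1c(O)cc(OCc2ccccc2)cc1OCc1ccccc1 | intermediate
15 | 4,6-bis(benzyloxy)-2,3-dihydro-1-benzofuran-2-ol, racemic | OC1Cc2c(OCc3ccccc3)cc(OCc3ccccc3)cc2O1 | intermediate
16 | potassium 3,5-bis(benzyloxy)-2-(2-oxoethyl)phenolate (ring-opened lactol, not isolated) | O=CCc1c([O-])cc(OCc2ccccc2)cc1OCc1ccccc1.[K+] | intermediate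
17 | sulfonium benzylide of 8 (not isolated) | C[C@H]1CC[C@H]2C[C@@H]1[S+]([CH-]c1cc(OCC=C)c3OC(c4ccccc4)(c4ccccc4)Oc3c1)C2(C)C | intermediate
18 | 2-{[(2S,3S)-3-(7-(allyloxy)-2,2-diphenyl-1,3-benzodioxol-5-yl)oxiran-2-yl]methyl}-3,5-bis(benzyloxy)phenol (not isolated) | Oc1cc(OCc2ccccc2)cc(OCc2ccccc2)c1C[C@@H]1O[C@H]1c1cc(OCC=C)c2OC(c3ccccc3)(c3ccccc3)Oc2c1 | intermediate
19 | (2R,3S)-2-[7-(allyloxy)-2,2-diphenyl-1,3-benzodioxol-5-yl]-5,7-bis(benzyloxy)chroman-3-ol | C=CCOc1cc([C@H]2Oc3cc(OCc4ccccc4)cc(OCc4ccccc4)c3C[C@@H]2O)cc2OC(c3ccccc3)(c3ccccc3)Oc12 | intermediate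
20 | (2R,3S)-5,7-bis(benzyloxy)-2-(7-hydroxy-2,2-diphenyl-1,3-benzodioxol-5-yl)chroman-3-ol | Oc1cc([C@H]2Oc3cc(OCc4ccccc4)cc(OCc4ccccc4)c3C[C@@H]2O)cc2OC(c3ccccc3)(c3ccccc3)Oc12 | intermediate
21 | 3,4,5-tris(benzyloxy)benzoyl chloride | O=C(Cl)c1cc(OCc2ccccc2)c(OCc2ccccc2)c(OCc2ccccc2)c1 | starting material
22 | 6-[(2R,3S)-5,7-bis(benzyloxy)-3-hydroxychroman-2-yl]-2,2-diphenyl-1,3-benzodioxol-4-yl 3,4,5-tris(benzyloxy)benzoate | O=C(Oc1cc([C@H]2Oc3cc(OCc4ccccc4)cc(OCc4ccccc4)c3C[C@@H]2O)cc2OC(c3ccccc3)(c3ccccc3)Oc12)c1cc(OCc2ccccc2)c(OCc2ccccc2)c(OCc2ccccc2)c1 | intermediate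
23 | gallocatechin 3'-O-gallate, (2R,3S) | O=C(Oc1cc([C@H]2Oc3cc(O)cc(O)c3C[C@@H]2O)cc(O)c1O)c1cc(O)c(O)c(O)c1 | target

**Count and risks**

Total step count: 13. Longest linear sequence: 9 steps (steps 1–4, 6, 10–13).

Steps most likely to fail:

Step 10 (Proposed new method). The phenoxide may open the epoxide in the 5-exo mode before acidification, the ylide may be consumed by proton transfer from the arylacetaldehyde with aldol loss of the aldehyde, or the facial selectivity of the ylide addition may be too low. The fallback uses known chemistry, sets out from bromide 5 and lactol 15, and comes back at 19. Bromide 5 is heated with triethyl phosphite (Arbuzov reaction) to give diethyl {[7-(allyloxy)-2,2-diphenyl-1,3-benzodioxol-5-yl]methyl}phosphonate F1. Horner–Wadsworth–Emmons olefination of lactol 15 with F1 (KOt-Bu, 2.2 equiv, THF) should give 2-[(2E)-3-(7-(allyloxy)-2,2-diphenyl-1,3-benzodioxol-5-yl)prop-2-en-1-yl]-3,5-bis(benzyloxy)phenol F2. The phenol is silylated (TBSCl, imidazole) to the TBS ether F3. Shi epoxidation with the L-fructose-derived ketone (Oxone, K2CO3 buffer, MeCN/DMM/H2O, 0 °C) should epoxidise the trans-disubstituted styrenyl alkene, and not the monosubstituted allyl ether, to the (2S,3S)-epoxide TBS ether F4. Buffered desilylation (TBAF/AcOH, THF, 0 °C) liberates epoxy phenol 18, which is cyclised with catalytic CSA to 19.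

Step 12. The secondary 3-OH may be acylated as well, or the aroyl group may migrate between oxygens. The fallback sets out from 19 and comes back at 22. The 3-OH of 19 is silylated (TBSOTf, 2,6-lutidine) to the 3-O-TBS allyl ether F5. Deallylation as in step 11 gives the 3-O-TBS phenol F6. Acylation with 21 (Et3N, DMAP, CH2Cl2) gives the 3-O-TBS ester F7. Desilylation with HF·pyridine in THF gives 22.

Step 9. The electron-rich free phenol may be over-oxidised by periodate or osmium, or the lactol may dehydrate to the benzofuran. The fallback sets out from 12 and comes back at 15. Phenol 12 is acetylated (Ac2O, pyridine) to 2-allyl-3,5-bis(benzyloxy)phenyl acetate F8. Ozonolysis (O3, CH2Cl2/MeOH, −78 °C, indicator; Me2S) gives 3,5-bis(benzyloxy)-2-(2-oxoethyl)phenyl acetate F9. Methanolysis of the acetate (K2CO3, MeOH, 0 °C) frees the phenol, which closes onto the aldehyde to give lactol 15.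

**Further compounds**

F1 | step 10 | diethyl {[7-(allyloxy)-2,2-diphenyl-1,3-benzodioxol-5-yl]methyl}phosphonate | CCOP(=O)(OCC)Cc1cc(OCC=C)c2OC(c3ccccc3)(c3ccccc3)Oc2c1
F2 | step 10 | 2-[(2E)-3-(7-(allyloxy)-2,2-diphenyl-1,3-benzodioxol-5-yl)prop-2-en-1-yl]-3,5-bis(benzyloxy)phenol | Oc1cc(OCc2ccccc2)cc(OCc2ccccc2)c1C/C=C/c1cc(OCC=C)c2OC(c3ccccc3)(c3ccccc3)Oc2c1
F3 | step 10 | tert-butyldimethylsilyl ether of F2 | CC(C)(C)[Si](C)(C)Oc1cc(OCc2ccccc2)cc(OCc2ccccc2)c1C/C=C/c1cc(OCC=C)c2OC(c3ccccc3)(c3ccccc3)Oc2c1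
F4 | step 10 | (2S,3S)-epoxide of F3 (TBS ether of 18) | CC(C)(C)[Si](C)(C)Oc1cc(OCc2ccccc2)cc(OCc2ccccc2)c1C[C@@H]1O[C@H]1c1cc(OCC=C)c2OC(c3ccccc3)(c3ccccc3)Oc2c1
F5 | step 12 | 3-O-tert-butyldimethylsilyl ether of 19 | C=CCOc1cc([C@H]2Oc3cc(OCc4ccccc4)cc(OCc4ccccc4)c3C[C@@H]2O[Si](C)(C)C(C)(C)C)cc2OC(c3ccccc3)(c3ccccc3)Oc12
F6 | step 12 | 3-O-tert-butyldimethylsilyl ether of 20 | Oc1cc([C@H]2Oc3cc(OCc4ccccc4)cc(OCc4ccccc4)c3C[C@@H]2O[Si](C)(C)C(C)(C)C)cc2OC(c3ccccc3)(c3ccccc3)Oc12
F7 | step 12 | 3-O-tert-butyldimethylsilyl ether of 22 | O=C(Oc1cc([C@H]2Oc3cc(OCc4ccccc4)cc(OCc4ccccc4)c3C[C@@H]2O[Si](C)(C)C(C)(C)C)cc2OC(c3ccccc3)(c3ccccc3)Oc12)c1cc(OCc2ccccc2)c(OCc2ccccc2)c(OCc2ccccc2)c1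
F8 | step 9 | 2-allyl-3,5-bis(benzyloxy)phenyl acetate | CC(=O)Oc1cc(OCc2ccccc2)cc(OCc2ccccc2)c1CC=C
F9 | step 9 | 3,5-bis(benzyloxy)-2-(2-oxoethyl)phenyl acetate | CC(=O)Oc1cc(OCc2ccccc2)cc(OCc2ccccc2)c1CC=O
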